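**Retrosynthetic overview**
Grevirobstol B <= its ring A methyl ether (BBr3) <= the same 22-membered macrocycle with an E double bond between the benzylic carbon of ring B and the next chain carbon (H2).
That macrocycle <= an acyclic aldehyde/phosphonate in one flask. An intramolecular Horner-Wadsworth-Emmons olefination joins the future benzylic carbon (a 4-pyranon-2-ylmethyl phosphonate carbon) to the chain terminus (an aldehyde carbon); hydroxide then opens the 4-pyrone, and the freed trione folds by a transannular aldol condensation into ring B.
Enabling feature: in ring B the ether-bearing carbon C1, the hydroxylated carbons C2 and C4, C3, C5, the alkylated carbon C6 and the benzylic CH2 (C7) are the seven carbons of a 1-aryloxyheptane-2,4,6-trione. The resorcinol 1,3-oxygen pattern marks the carbonyl groups, C7 is the chain end that a phosphonate can activate, and the hindered diaryl ether bond O-C1 can start as a plain ArO-CH2 ether.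
Pyrone phosphonate <= aryl propargyl ether (C1-C3) + N-methoxy-N-methylcarbamoyl chloride (C4) + diethyl (2-oxopropyl)phosphonate (C5-C7). Ring A with its C16 alkenyl chain <= 1-bromo-3,5-dimethoxybenzene, 11-bromoundec-1-ene and 1,5-dibromopentane by two Grignard cross-couplings.
Order of rings: ring A is bought; the temporary 4-pyrone ring is closed in step 6; the macrocycle and then ring B are closed in step 8, in which the pyrone ring disappears.

Key step: step 8

Remark on the chemistry: the locants C1 to C7 defined above are used for ring B and for its acyclic and pyrone precursors alike; the new alkene is drawn E, but its geometry has no consequence because step 9 removes it.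

**Step 1**
Reactants: 1 11-bromoundec-1-ene; 2 1,5-dibromopentane
Product: 4 16-bromohexadec-1-ene, via undec-10-enylmagnesium bromide 3 (not isolated)
Conditions: 1, Mg, THF, 40 °C; then added to 2 (4 equiv), Li2CuCl4 (2 mol %), THF, -10 to 0 °C
Reagents that add atoms: none
Why: Copper-catalysed Kumada-type cross-coupling of a primary alkyl Grignard reagent with a primary alkyl bromide is reliable, and the excess of symmetrical 2 should hold double coupling down.

**Step 2**
Reactants: 5 1-bromo-3,5-dimethoxybenzene; 4 16-bromohexadec-1-ene
Product: 7 1-(hexadec-15-en-1-yl)-3,5-dimethoxybenzene, via 3,5-dimethoxyphenylmagnesium bromide 6 (not isolated)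
Conditions: 5, Mg, THF, reflux; 6 and TMEDA added slowly to 4, FeCl3 (5 mol %), THF, 0 °C
Reagents that add atoms: none
Why: Iron-catalysed Kumada-type cross-coupling of an aryl Grignard reagent with a primary alkyl bromide joins ring A to the chain, and the remote terminal alkene and the methyl ethers are inert to it.

**Step 3**
Reactants: 7 1-(hexadec-15-en-1-yl)-3,5-dimethoxybenzene
Product: 8 3-(hexadec-15-en-1-yl)-5-methoxyphenol
Conditions: NaSEt (3 equiv), DMF, 140 °C; aq HCl work-up
Reagents that add atoms: none
Why: Nucleophilic (SN2) O-demethylation of an aryl methyl ether by thiolate should stop after one methyl group, because the phenoxide formed makes the second aryloxide a far poorer leaving group, and this desymmetrises ring A.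

**Step 4**
Reactants: 8 3-(hexadec-15-en-1-yl)-5-methoxyphenol; 9 propargyl bromide (3-bromoprop-1-yne)
Product: 10 1-(hexadec-15-en-1-yl)-3-methoxy-5-(prop-2-yn-1-yloxy)benzene
Conditions: K2CO3, acetone, reflux
Reagents that add atoms: none
Why: Williamson ether synthesis (SN2 at a primary propargylic bromide) forms, without any hindrance, the O-C1 bond that will end as the doubly ortho-substituted diaryl ether bond.

**Step 5**
Reactants: 10 1-(hexadec-15-en-1-yl)-3-methoxy-5-(prop-2-yn-1-yloxy)benzene; 11 N-methoxy-N-methylcarbamoyl chloride
Product: 13 4-[3-(hexadec-15-en-1-yl)-5-methoxyphenoxy]-N-methoxy-N-methylbut-2-ynamide, via lithium acetylide 12 (not isolated)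
Conditions: n-BuLi (1.05 equiv), THF, -78 °C; then 11, -78 to 0 °C
Reagents that add atoms: none
Why: Deprotonation of the terminal alkyne, far faster at -78 °C than ring lithiation, followed by acylation of the acetylide with the carbamoyl chloride is the standard one-step route to alkynyl Weinreb amides and adds C4.

**Step 6**
Reactants: 14 diethyl (2-oxopropyl)phosphonate; 13 4-[3-(hexadec-15-en-1-yl)-5-methoxyphenoxy]-N-methoxy-N-methylbut-2-ynamide
Product: 17 diethyl [(6-{[3-(hexadec-15-en-1-yl)-5-methoxyphenoxy]methyl}-4-oxo-4H-pyran-2-yl)methyl]phosphonate, via keto phosphonate dianion 15 (not isolated), via alkynyl diketone 16 (not isolated)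
Conditions: 14, NaH, THF, 0 °C, then n-BuLi, 0 °C; 13, -78 to -20 °C; cold 1 M HCl; crude 16, p-TsOH·H2O (10 mol %), toluene, 60 °C
Reagents that add atoms: none
Why: The dianion of the beta-keto phosphonate is acylated at its last-formed, most nucleophilic (gamma) carbon by the Weinreb amide, which releases the ynone only on the acidic quench, and acid-catalysed 6-endo-dig oxa-Michael cyclisation of the enol onto the ynone is the standard route from acetylenic beta-diketones to 4-pyrones.

**Step 7**
Reactants: 17 diethyl [(6-{[3-(hexadec-15-en-1-yl)-5-methoxyphenoxy]methyl}-4-oxo-4H-pyran-2-yl)methyl]phosphonate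
Product: 19 diethyl [(6-{[3-methoxy-5-(15-oxopentadecyl)phenoxy]methyl}-4-oxo-4H-pyran-2-yl)methyl]phosphonate, via terminal 1,2-diol 18 (not isolated)
Conditions: OsO4 (2 mol %), NaIO4 (4 equiv), 2,6-lutidine, dioxane-H2O 3:1, rt
Reagents that add atoms: osmium tetroxide, O=[Os](=O)(=O)=O (catalytic oxygen carrier); sodium periodate, [Na+].[O-]I(=O)(=O)=O (terminal oxygen source)
Why: Lemieux-Johnson oxidation (dihydroxylation, then periodate glycol cleavage) attacks the only isolated electron-rich alkene, leaves the electron-poor pyrone double bonds and the arene alone, and trims the chain to the fifteen carbons needed.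

**Step 8**
Reactants: 19 diethyl [(6-{[3-methoxy-5-(15-oxopentadecyl)phenoxy]methyl}-4-oxo-4H-pyran-2-yl)methyl]phosphonate
Product: 22 ring A O-methyl ether of (E)-didehydrogrevirobstol B (styrene bond between C7 and the next chain carbon), via macrocyclic alkenylpyrone 20 (not isolated), via macrocyclic enetrione 21 (not isolated)
Conditions: K2CO3 (6 equiv), 18-crown-6 (12 equiv), toluene, 70 °C, 19 added by syringe pump over 12 h (final 1 mM); then degassed 2 M aq KOH-EtOH, 80 °C, Ar; aq HCl to pH 3
Reagents that add atoms: water, O (delivered as aqueous KOH, [K+].[OH-])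
Why: Proposed new method: K2CO3/18-crown-6 deprotonates C7, the carbon between the phosphonate and the pyrone (a vinylogous beta-keto phosphonate and the most acidic carbon of 19), and its intramolecular Horner-Wadsworth-Emmons reaction with the chain aldehyde closes the 24-membered ring of 20 (counted through the pyran oxygen) under pseudo-high dilution, the loss of diethyl phosphate making this the only irreversible outcome even if the less acidic OCH2 group (C1) adds reversibly to the aldehyde. Hydroxide then adds to C2 or C6 of the 4-pyrone, the ring opens to the 26-membered 1-aryloxy-2,4,6-trione 21, and C1 attacks the C6 carbonyl across the ring in a 6-(enolendo)-exo-trig aldol addition, after which loss of water and enolisation give ring B and leave the 22-membered macrocycle. The closest known reaction types are macrocyclising Horner-Wadsworth-Emmons olefinations, the alkali-induced conversion of 2,6-dimethyl-4-pyrone through heptane-2,4,6-trione into orcinol, and the biomimetic aldol folding of cinnamoyl-terminated poly-beta-carbonyl chains to stilbene resorcinols; new are their union in one flask, the transannular setting and an aryloxymethylene group as the aldol donor. Two selectivities are needed: C7 must olefinate the distant aldehyde and not the C2 carbonyl, which the pyrone mask secures by tying C2 up as an enol ether carbon on the far side of the ring, and the fold must use C1 and not C7 as donor, which the olefination itself secures, since C7 has become a vinylic CH without enolisable hydrogen and C1, acidified by its aryloxy group, is the only terminal donor that can form a six-membered ring. Oxa-Michael addition, Michael addition of C3 and hydration of the enone are reversible in base whereas aromatisation is not, and the dilution that serves the ring closure also suppresses the intermolecular aldol dimerisation of the trione. No stereocenter is formed, and the alkene geometry (E expected) is erased in step 9.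

**Step 9**
Reactants: 22 ring A O-methyl ether of (E)-didehydrogrevirobstol B
Product: 23 grevirobstol B ring A methyl ether
Conditions: H2 (1 atm), Pd/C (10 wt % Pd on carbon), EtOAc-EtOH, rt
Reagents that add atoms: none
Why: Heterogeneous catalytic hydrogenation saturates the disubstituted styrene bond under conditions that leave the phenols, the aryl methyl ether and the diaryl ether untouched.

**Step 10**
Reactants: 23 grevirobstol B ring A methyl ether
Product: 24 grevirobstol B
Conditions: BBr3 (5 equiv), CH2Cl2, -78 °C to rt; then H2O
Reagents that add atoms: none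
Why: Lewis acid-mediated aryl methyl ether cleavage with BBr3 (bromide attacks the methyl group of the boron-complexed ether) cannot touch the diaryl ether, whose two carbons are sp2, and the saturated chain is inert.

**Compound list**
1 | 11-bromoundec-1-ene | C=CCCCCCCCCCBr | starting material
2 | 1,5-dibromopentane | BrCCCCCBr | starting material
3 | undec-10-enylmagnesium bromide | C=CCCCCCCCCC[Mg]Br | intermediate
4 | 16-bromohexadec-1-ene | C=CCCCCCCCCCCCCCCBr | intermediate
5 | 1-bromo-3,5-dimethoxybenzene | COc1cc(Br)cc(OC)c1 | starting material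
6 | 3,5-dimethoxyphenylmagnesium bromide | COc1cc([Mg]Br)cc(OC)c1 | intermediate
7 | 1-(hexadec-15-en-1-yl)-3,5-dimethoxybenzene | COc1cc(CCCCCCCCCCCCCCC=C)cc(OC)c1 | intermediate
8 | 3-(hexadec-15-en-1-yl)-5-methoxyphenol | COc1cc(O)cc(CCCCCCCCCCCCCCC=C)c1 | intermediate
9 | propargyl bromide (3-bromoprop-1-yne) | C#CCBr | starting material
10 | 1-(hexadec-15-en-1-yl)-3-methoxy-5-(prop-2-yn-1-yloxy)benzene | COc1cc(OCC#C)cc(CCCCCCCCCCCCCCC=C)c1 | intermediate
11 | N-methoxy-N-methylcarbamoyl chloride | CON(C)C(=O)Cl | starting material
12 | lithium acetylide of 10 | COc1cc(OCC#C[Li])cc(CCCCCCCCCCCCCCC=C)c1 | intermediate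
13 | 4-[3-(hexadec-15-en-1-yl)-5-methoxyphenoxy]-N-methoxy-N-methylbut-2-ynamide | COc1cc(OCC#CC(=O)N(C)OC)cc(CCCCCCCCCCCCCCC=C)c1 | intermediate
14 | diethyl (2-oxopropyl)phosphonate | CCOP(=O)(CC(C)=O)OCC | starting material
15 | sodium lithium dianion of 14 (deprotonated at C1 and C3 of the oxopropyl group) | [Na+].[Li+].[CH2-]C(=O)[CH-]P(=O)(OCC)OCC | intermediate
16 | diethyl {7-[3-(hexadec-15-en-1-yl)-5-methoxyphenoxy]-2,4-dioxohept-5-yn-1-yl}phosphonate | CCOP(=O)(CC(=O)CC(=O)C#CCOc1cc(OC)cc(CCCCCCCCCCCCCCC=C)c1)OCC | intermediate
17 | diethyl [(6-{[3-(hexadec-15-en-1-yl)-5-methoxyphenoxy]methyl}-4-oxo-4H-pyran-2-yl)methyl]phosphonate | CCOP(=O)(Cc1cc(=O)cc(COc2cc(OC)cc(CCCCCCCCCCCCCCC=C)c2)o1)OCC | intermediate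
18 | racemic terminal 1,2-diol from 17 (15,16-dihydroxyhexadecyl chain) | CCOP(=O)(Cc1cc(=O)cc(COc2cc(OC)cc(CCCCCCCCCCCCCCC(O)CO)c2)o1)OCC | intermediate
19 | diethyl [(6-{[3-methoxy-5-(15-oxopentadecyl)phenoxy]methyl}-4-oxo-4H-pyran-2-yl)methyl]phosphonate | CCOP(=O)(Cc1cc(=O)cc(COc2cc(OC)cc(CCCCCCCCCCCCCCC=O)c2)o1)OCC | intermediate
20 | macrocyclic alkenylpyrone: 4-pyrone bearing at one alpha carbon the CH2-O link to ring A and at the other (E)-CH=CH(CH2)14 back to ring A (ring A: 1-oxy, 3-methoxy, 5-alkyl) | COc1cc2cc(c1)OCc3cc(=O)cc(o3)/C=C/CCCCCCCCCCCCCC2 | intermediate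
21 | macrocyclic enetrione: ring A-O-CH2-CO-CH2-CO-CH2-CO-(E)-CH=CH-(CH2)14-ring A, 26-membered | COc1cc2cc(c1)OCC(=O)CC(=O)CC(=O)/C=C/CCCCCCCCCCCCCC2 | intermediate
22 | ring A O-methyl ether of (E)-didehydrogrevirobstol B: 22-membered ring, ring B with OAr at C1, OH at C2 and C4, (E)-CH=CH(CH2)14 at C6 | COc1cc2cc(c1)Oc3c(O)cc(O)cc3/C=C/CCCCCCCCCCCCCC2 | intermediate
23 | grevirobstol B ring A methyl ether | COc1cc2cc(c1)Oc3c(O)cc(O)cc3CCCCCCCCCCCCCCCC2 | intermediate
24 | grevirobstol B | Oc1cc2cc(c1)Oc1c(O)cc(O)cc1CCCCCCCCCCCCCCCC2 | target

**Total step count:** 10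
**Longest linear sequence:** 10 steps (1 to 24)

**Steps most likely to fail**

*Step 8 (Proposed new method).*
- What may go wrong in the first stage: oligomerisation may outrun ring closure.
- What may go wrong in the second stage: the fold may be overtaken by hydration of the enone followed by retro-aldol cleavage of the new bond, by base-induced deconjugation of the enone (which would turn C7 into an aldol donor), or by Michael closure through C3.
- Fallback, known chemistry only, setting out from 8. An Ullmann-type diaryl ether coupling with commercially available 2-bromo-3,5-dimethoxybenzaldehyde (O=Cc1cc(OC)cc(OC)c1Br; CuI, N,N-dimethylglycine, Cs2CO3, dioxane, 100 °C) should give 2-[3-(hexadec-15-en-1-yl)-5-methoxyphenoxy]-3,5-dimethoxybenzaldehyde F1. Wittig methylenation (Ph3P=CH2, THF) should give 1-ethenyl-2-[3-(hexadec-15-en-1-yl)-5-methoxyphenoxy]-3,5-dimethoxybenzene F2. Ring-closing metathesis (second-generation Grubbs catalyst, RuCl2(=CHPh)(PCy3)(SIMes), CH2Cl2, reflux, 1 mM) closes the same bond as an alkene and should give (E)-didehydrogrevirobstol B trimethyl ether F3. Hydrogenation (H2, Pd/C) gives grevirobstol B trimethyl ether F4. BBr3 then removes all three methyl groups, and the route is rejoined at 24.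

*Step 6.*
- What may go wrong: conjugate addition of the dianion to the alkynyl amide in place of attack at its carbonyl group, or closure of the phosphonate carbon onto the ynone in place of the enol oxygen, may take over.
- Fallback, setting out from 10. The acetylide 12 is formylated with DMF to 4-[3-(hexadec-15-en-1-yl)-5-methoxyphenoxy]but-2-ynal F5. Aldol addition of dianion 15 at -78 °C (1,2-addition to an aldehyde, the best-established reaction of such dianions) should give racemic diethyl {7-[3-(hexadec-15-en-1-yl)-5-methoxyphenoxy]-4-hydroxy-2-oxohept-5-yn-1-yl}phosphonate F6. Oxidation of the propargylic alcohol with MnO2 in CH2Cl2 gives 16, which closes under acid catalysis, and the route is rejoined at 17.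

*Step 2.*
- What may go wrong: homocoupling of the aryl Grignard reagent and beta-hydride elimination at the alkyl-iron stage may consume both partners.
- Fallback, setting out from 3, with the disconnection moved by one carbon to a benzylic electrophile. Li2CuCl4-catalysed coupling of 3 with excess 1,4-dibromobutane (BrCCCCBr) should give 15-bromopentadec-1-ene F7. Mg in THF converts it into pentadec-14-enylmagnesium bromide F8. Li2CuCl4-catalysed coupling of this with commercially available 3,5-dimethoxybenzyl bromide (COc1cc(CBr)cc(OC)c1) rejoins the route at 7.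

**Further compounds**
F1 | step 8 | 2-[3-(hexadec-15-en-1-yl)-5-methoxyphenoxy]-3,5-dimethoxybenzaldehyde | O=Cc1cc(OC)cc(OC)c1Oc1cc(OC)cc(CCCCCCCCCCCCCCC=C)c1
F2 | step 8 | 1-ethenyl-2-[3-(hexadec-15-en-1-yl)-5-methoxyphenoxy]-3,5-dimethoxybenzene | C=Cc1cc(OC)cc(OC)c1Oc1cc(OC)cc(CCCCCCCCCCCCCCC=C)c1
F3 | step 8 | (E)-didehydrogrevirobstol B trimethyl ether | COc1cc2cc(c1)Oc3c(OC)cc(OC)cc3/C=C/CCCCCCCCCCCCCC2
F4 | step 8 | grevirobstol B trimethyl ether | COc1cc2cc(c1)Oc3c(OC)cc(OC)cc3CCCCCCCCCCCCCCCC2
F5 | step 6 | 4-[3-(hexadec-15-en-1-yl)-5-methoxyphenoxy]but-2-ynal | COc1cc(OCC#CC=O)cc(CCCCCCCCCCCCCCC=C)c1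
F6 | step 6 | racemic diethyl {7-[3-(hexadec-15-en-1-yl)-5-methoxyphenoxy]-4-hydroxy-2-oxohept-5-yn-1-yl}phosphonate | CCOP(=O)(CC(=O)CC(O)C#CCOc1cc(OC)cc(CCCCCCCCCCCCCCC=C)c1)OCC
F7 | step 2 | 15-bromopentadec-1-ene | C=CCCCCCCCCCCCCCBr
F8 | step 2 | pentadec-14-enylmagnesium bromide | C=CCCCCCCCCCCCCC[Mg]Br
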